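**Plan**
1. Cuts, in retrosynthetic order (cyclohexanone numbering: C1 carbonyl/carbinol, C2 CH, C3 CMe2, C4 CHX): the C1–CH3 bond (Grignard on a ketone), the C4–Br bond (SN2 on an axial alcohol), then the bond from the linker CH2 to cyclohexane C2 (enolate C‑alkylation), which separates an iodoethyl bromo‑oxane from a cyclohexenyl silyl ether; further back the oxane O–C2/C3–Br bonds (bromo‑etherification) and the cyclohexane C2–C3 bond (epoxide cyclisation).
2. Forward order: the oxane is closed first on (3S,6E)‑nerolidol and its prenyl tail is trimmed to CH2CH2I; the carbocycle is closed from an epoxy β‑keto ester (prenol + allyl acetoacetate); the two rings are joined, then Br and CH3 are put on the carbocycle.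
3. Feature that makes the union possible: cyclohexane C2 is α to the latent C1 carbonyl, wedged between it and the quaternary C3, and C4 (1,3 to C2) carries a heteroatom; an allyl carboxylate on C2 fixes the enolate regiochemistry and leaves as CO2 before the union.
4. C4 is carried as the (S)‑silyl ether, which steers the alkylation at C2 trans to itself, and is then exchanged for bromide with inversion; a bromide at C4 during the alkylation would give the wrong C2 epimer.
5. Stereochemistry: oxane C6 from nerolidol, oxane C2/C3 from anti addition across the E‑olefin (diastereomer separation needed); carbocycle C4 from Sharpless epoxidation followed by SN2 inversion, C2 from the substrate‑controlled alkylation, C1 from equatorial Grignard attack.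

Key step: step 10

Remark: natural (+)‑(3S,6E)‑nerolidol is taken as a commercial, enantiomerically enriched terpene alcohol; locants in the text follow the name of the compound under discussion.

Step 1
Reactants: 1 (3S,6E)-nerolidol [(3S,6E)-3,7,11-trimethyldodeca-1,6,10-trien-3-ol]
Product: 2 (2S,3R,6S)-3-bromo-6-ethenyl-2,6-dimethyl-2-(4-methylpent-3-en-1-yl)oxane
Conditions: TBCO, MeNO2, 0 °C → rt, dark; chromatography
Reagents that add atoms: 2,4,4,6-tetrabromocyclohexa-2,5-dien-1-one (TBCO), O=C1C(Br)=CC(Br)(Br)C=C1Br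
Why: Bromonium‑induced cycloetherification (6‑endo, Markovnikov): the tertiary hydroxyl opens the 6,7‑bromonium ion at its tertiary carbon anti to bromine, so the E‑olefin fixes the C2/C3 relationship (Br cis to the C2 methyl) and the carbinol centre becomes C6; that centre gives little facial bias, so 2 should need chromatographic separation from its (2R,3S,6S) isomer and from 5‑exo products.

Step 2
Reactants: 2 (2S,3R,6S)-3-bromo-6-ethenyl-2,6-dimethyl-2-(4-methylpent-3-en-1-yl)oxane
Product: 4 3-[(2S,3R,6S)-3-bromo-6-ethenyl-2,6-dimethyloxan-2-yl]propanal, via ozonide 3 (not isolated)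
Conditions: O3 (1 equiv, Sudan Red end‑point), CH2Cl2, −78 °C; then Me2S, −78 °C → rt
Reagents that add atoms: ozone, O=[O+][O-]
Why: Criegee ozonolysis with reductive work‑up, chemoselective because the electron‑rich trisubstituted olefin adds ozone much faster than the monosubstituted vinyl group on the ether carbon; no stereocentre is touched.

Step 3
Reactants: 4 3-[(2S,3R,6S)-3-bromo-6-ethenyl-2,6-dimethyloxan-2-yl]propanal
Product: 5 3-[(2S,3R,6S)-3-bromo-6-ethenyl-2,6-dimethyloxan-2-yl]propanoic acid
Conditions: NaClO2, NaH2PO4, 2-methylbut-2-ene, t-BuOH/H2O, 0 °C → rt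
Reagents that add atoms: sodium chlorite, [Na+].[O-]Cl=O
Why: Pinnick oxidation under buffered conditions, with 2‑methylbut‑2‑ene scavenging hypochlorous acid so that the vinyl group and the secondary bromide survive.

Step 4
Reactants: 5 3-[(2S,3R,6S)-3-bromo-6-ethenyl-2,6-dimethyloxan-2-yl]propanoic acid
Product: 7 (2S,3R,6S)-3-bromo-6-ethenyl-2-(2-iodoethyl)-2,6-dimethyloxane, via Barton ester 6 (not isolated)
Conditions: 1-hydroxypyridine-2(1H)-thione, DCC, DMAP (cat.), CH2Cl2, rt, dark; then CHI3, PhH, hν, rt
Reagents that add atoms: iodoform, IC(I)I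
Why: Barton decarboxylative iodination: the thiohydroxamate ester fragments to the primary alkyl radical, which abstracts iodine from iodoform faster than it can cyclise onto the vinyl group, giving the nor‑iodide with the oxane stereocentres untouched.

Step 5
Reactants: 8 3-methylbut-2-en-1-ol (prenol)
Product: 9 [(2S)-3,3-dimethyloxiran-2-yl]methanol
Conditions: Ti(Oi-Pr)4 (cat.), L-(+)-diethyl tartrate (cat.), t-BuOOH, 4 Å MS, CH2Cl2, −20 °C
Reagents that add atoms: tert-butyl hydroperoxide, CC(C)(C)OO
Why: Sharpless asymmetric epoxidation of the allylic alcohol; the L‑(+)‑tartrate/titanium catalyst delivers oxygen to the olefin face that gives the (2S)‑epoxide, the only source of absolute configuration for the carbocycle.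

Step 6
Reactants: 9 [(2S)-3,3-dimethyloxiran-2-yl]methanol
Product: 10 [(2S)-3,3-dimethyloxiran-2-yl]methyl trifluoromethanesulfonate
Conditions: Tf2O, 2,6-lutidine, CH2Cl2, −78 °C; used cold without purification
Reagents that add atoms: trifluoromethanesulfonic anhydride, O=S(=O)(OS(=O)(=O)C(F)(F)F)C(F)(F)F
Why: O‑Sulfonylation of the primary alcohol at low temperature gives a primary triflate reactive enough to be displaced at −78 °C before the epoxide can be attacked; the stereocentre is not involved.

Step 7
Reactants: 11 prop-2-en-1-yl 3-oxobutanoate (allyl acetoacetate); 10 [(2S)-3,3-dimethyloxiran-2-yl]methyl trifluoromethanesulfonate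
Product: 13 prop-2-en-1-yl 5-[(2S)-3,3-dimethyloxiran-2-yl]-3-oxopentanoate, via acetoacetate dianion 12 (not isolated)
Conditions: NaH, THF, 0 °C; n-BuLi, 0 °C; then 10, −78 → −40 °C; AcOH
Reagents that add atoms: none
Why: γ‑Alkylation of the acetoacetate dianion, whose terminal carbanion is the more reactive site, by SN2 at the primary triflate carbon; quenching cold keeps the resulting β‑keto ester anion from opening the epoxide.

Step 8
Reactants: 13 prop-2-en-1-yl 5-[(2S)-3,3-dimethyloxiran-2-yl]-3-oxopentanoate
Product: 14 prop-2-en-1-yl (5S)-5-hydroxy-6,6-dimethyl-2-oxocyclohexane-1-carboxylate (C1 epimers/enol)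
Conditions: SnCl4 (1.1 equiv), CH2Cl2, −78 → −20 °C; aq. NaHCO3
Reagents that add atoms: none
Why: Lewis‑acid‑promoted epoxide‑initiated cation–olefin‑type cyclisation (6‑endo opening): the tin‑chelated β‑keto ester attacks through carbon at the tertiary epoxide carbon via a chair transition state, forming the ring bond between the ester‑bearing carbon and the new gem‑dimethyl carbon, while the C–O bond at the stereocentre stays intact, so C5 is (S) with the hydroxyl equatorial.

Step 9
Reactants: 14 prop-2-en-1-yl (5S)-5-hydroxy-6,6-dimethyl-2-oxocyclohexane-1-carboxylate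
Product: 16 {[(4S)-3,3-dimethyl-4-[(trimethylsilyl)oxy]cyclohex-1-en-1-yl]oxy}(trimethyl)silane, via bis-silyl keto ester 15 (not isolated)
Conditions: Pd(PPh3)4 (3 mol %), Me3SiNMe2 (2.5 equiv), CH2Cl2, rt; then PhMe, 100 °C; used crude
Reagents that add atoms: N,N-dimethyl-1,1,1-trimethylsilanamine, CN(C)[Si](C)(C)C
Why: Tsuji–Trost‑type palladium(0) allyl transfer to the silylamine unmasks the acid as its trimethylsilyl ester (the silylamine also silylates the C5 hydroxyl), and thermal decarboxylative 1,5‑silyl migration of the silyl β‑keto ester then delivers the enol silyl ether regiospecifically towards the carbon that carried the carboxyl group, next to the quaternary carbon.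

Step 10
Reactants: 16 {[(4S)-3,3-dimethyl-4-[(trimethylsilyl)oxy]cyclohex-1-en-1-yl]oxy}(trimethyl)silane; 7 (2S,3R,6S)-3-bromo-6-ethenyl-2-(2-iodoethyl)-2,6-dimethyloxane
Product: 19 (2R,4S)-2-{2-[(2S,3R,6S)-3-bromo-6-ethenyl-2,6-dimethyloxan-2-yl]ethyl}-4-hydroxy-3,3-dimethylcyclohexan-1-one, via lithium enolate 17 (not isolated), via O-silyl ketone 18 (not isolated)
Conditions: MeLi (1.0 equiv), THF, 0 °C; then 7, DMPU, −78 → −20 °C; NH4Cl; then citric acid, MeOH, 0 °C
Reagents that add atoms: none
Why: Methyllithium cleaves the vinylic O–Si bond of 16 and releases the Δ1,2 lithium enolate 17 regiospecifically under aprotic conditions, so the nucleophilic carbon is C2, the methylene between the enolate carbon and the quaternary C3, and it displaces iodide from the primary, β‑unbranched carbon of 7 in an SN2 C‑alkylation (closest known reaction type: regiospecific alkylation of lithium enolates generated from trimethylsilyl enol ethers, as used for 2‑alkyl‑3,3‑dimethylcyclohexanones). No ring is closed. The one new stereocentre, C2 of the cyclohexanone, is controlled by the C4 silyloxy group: in the half‑chair with C4–OSiMe3 pseudo‑equatorial the electrophile enters axially, anti to the pseudo‑axial C3 methyl and syn only to the axial C4–H, whereas the other half‑chair would force a 1,3‑diaxial clash with OSiMe3, so the chain should end trans to the C4 oxygen, (2R,4S). The step needs C‑ over O‑alkylation (lithium counter‑ion, soft iodide), regiochemical fidelity (no proton source, cold quench before the enolate can equilibrate) and chemoselectivity for the primary iodide over the secondary bromide of 7, which is flanked by a quaternary carbon and inert to SN2 at −20 °C. The trans product is the kinetic one and is taken on without exposure to base, because the C4 oxygen is next replaced by bromide with inversion, which converts trans‑(2R,4S) into the cis‑(2R,4R) pattern of the target. Mild acidic methanolysis in the work‑up removes the C4 trimethylsilyl group.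

Step 11
Reactants: 19 (2R,4S)-2-{2-[(2S,3R,6S)-3-bromo-6-ethenyl-2,6-dimethyloxan-2-yl]ethyl}-4-hydroxy-3,3-dimethylcyclohexan-1-one
Product: 20 (2R,4R)-4-bromo-2-{2-[(2S,3R,6S)-3-bromo-6-ethenyl-2,6-dimethyloxan-2-yl]ethyl}-3,3-dimethylcyclohexan-1-one
Conditions: PPh3, CBr4, CH2Cl2, 0 °C → rt
Reagents that add atoms: carbon tetrabromide, BrC(Br)(Br)Br
Why: Appel reaction: with the C2 chain equatorial the (4S)‑hydroxyl is axial, and its oxyphosphonium is displaced by bromide from the equatorial direction (SN2, inversion) to give the equatorial (4R)‑bromide cis to the side chain, under neutral conditions that leave the kinetic C2 centre, the ketone, the vinyl group and the oxane bromide untouched.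

Step 12
Reactants: 20 (2R,4R)-4-bromo-2-{2-[(2S,3R,6S)-3-bromo-6-ethenyl-2,6-dimethyloxan-2-yl]ethyl}-3,3-dimethylcyclohexan-1-one
Product: 21 (1S,2R,4R)-4-bromo-2-{2-[(2S,3R,6S)-3-bromo-6-ethenyl-2,6-dimethyloxan-2-yl]ethyl}-1,3,3-trimethylcyclohexan-1-ol
Conditions: MeMgBr, PhMe/Et2O, −78 → −40 °C; aq. NH4Cl
Reagents that add atoms: methylmagnesium bromide, C[Mg]Br
Why: Grignard 1,2‑addition: with the C2 chain and C4 bromine equatorial the axial trajectory is blocked by the axial C3 methyl, so methyl should add equatorially, anti to the C2 chain, giving the axial tertiary alcohol cis to the chain, (1S).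

**Compound list**
1 | (3S,6E)-nerolidol, (3S,6E)-3,7,11-trimethyldodeca-1,6,10-trien-3-ol | C=C[C@@](C)(O)CC/C=C(\C)CCC=C(C)C | starting material
2 | (2S,3R,6S)-3-bromo-6-ethenyl-2,6-dimethyl-2-(4-methylpent-3-en-1-yl)oxane | C=C[C@]1(C)CC[C@@H](Br)[C@](C)(CCC=C(C)C)O1 | intermediate
3 | ozonide of 2: 3-{2-[(2S,3R,6S)-3-bromo-6-ethenyl-2,6-dimethyloxan-2-yl]ethyl}-5,5-dimethyl-1,2,4-trioxolane | C=C[C@]1(C)CC[C@@H](Br)[C@](C)(CCC2OOC(C)(C)O2)O1 | intermediate (not isolated)
4 | 3-[(2S,3R,6S)-3-bromo-6-ethenyl-2,6-dimethyloxan-2-yl]propanal | C=C[C@]1(C)CC[C@@H](Br)[C@](C)(CCC=O)O1 | intermediate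
5 | 3-[(2S,3R,6S)-3-bromo-6-ethenyl-2,6-dimethyloxan-2-yl]propanoic acid | C=C[C@]1(C)CC[C@@H](Br)[C@](C)(CCC(=O)O)O1 | intermediate
6 | Barton ester: 2-thioxopyridin-1(2H)-yl 3-[(2S,3R,6S)-3-bromo-6-ethenyl-2,6-dimethyloxan-2-yl]propanoate | C=C[C@]1(C)CC[C@@H](Br)[C@](C)(CCC(=O)ON2C=CC=CC2=S)O1 | intermediate (not isolated)
7 | (2S,3R,6S)-3-bromo-6-ethenyl-2-(2-iodoethyl)-2,6-dimethyloxane | C=C[C@]1(C)CC[C@@H](Br)[C@](C)(CCI)O1 | intermediate
8 | 3-methylbut-2-en-1-ol (prenol) | CC(C)=CCO | starting material
9 | [(2S)-3,3-dimethyloxiran-2-yl]methanol | OC[C@@H]1OC1(C)C | intermediate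
10 | [(2S)-3,3-dimethyloxiran-2-yl]methyl trifluoromethanesulfonate | O=S(=O)(OC[C@@H]1OC1(C)C)C(F)(F)F | intermediate
11 | prop-2-en-1-yl 3-oxobutanoate (allyl acetoacetate) | C=CCOC(=O)CC(C)=O | starting material
12 | sodium lithium dianion of allyl acetoacetate (1,3-dienolate) | [Na+].[Li+].C=C([O-])C=C([O-])OCC=C | intermediate (not isolated)
13 | prop-2-en-1-yl 5-[(2S)-3,3-dimethyloxiran-2-yl]-3-oxopentanoate | C=CCOC(=O)CC(=O)CC[C@@H]1OC1(C)C | intermediate
14 | prop-2-en-1-yl (5S)-5-hydroxy-6,6-dimethyl-2-oxocyclohexane-1-carboxylate | C=CCOC(=O)C1C(=O)CC[C@H](O)C1(C)C | intermediate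
15 | trimethylsilyl (5S)-6,6-dimethyl-2-oxo-5-[(trimethylsilyl)oxy]cyclohexane-1-carboxylate | C[Si](C)(C)OC(=O)C1C(=O)CC[C@H](O[Si](C)(C)C)C1(C)C | intermediate (not isolated)
16 | {[(4S)-3,3-dimethyl-4-[(trimethylsilyl)oxy]cyclohex-1-en-1-yl]oxy}(trimethyl)silane | C[Si](C)(C)OC1=CC(C)(C)[C@@H](O[Si](C)(C)C)CC1 | intermediate
17 | lithium (4S)-3,3-dimethyl-4-[(trimethylsilyl)oxy]cyclohex-1-en-1-olate | [Li+].[O-]C1=CC(C)(C)[C@@H](O[Si](C)(C)C)CC1 | intermediate (not isolated)
18 | (2R,4S)-2-{2-[(2S,3R,6S)-3-bromo-6-ethenyl-2,6-dimethyloxan-2-yl]ethyl}-3,3-dimethyl-4-[(trimethylsilyl)oxy]cyclohexan-1-one | C=C[C@]1(C)CC[C@@H](Br)[C@](C)(CC[C@@H]2C(C)(C)[C@@H](O[Si](C)(C)C)CCC2=O)O1 | intermediate (not isolated)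
19 | (2R,4S)-2-{2-[(2S,3R,6S)-3-bromo-6-ethenyl-2,6-dimethyloxan-2-yl]ethyl}-4-hydroxy-3,3-dimethylcyclohexan-1-one | C=C[C@]1(C)CC[C@@H](Br)[C@](C)(CC[C@@H]2C(C)(C)[C@@H](O)CCC2=O)O1 | intermediate
20 | (2R,4R)-4-bromo-2-{2-[(2S,3R,6S)-3-bromo-6-ethenyl-2,6-dimethyloxan-2-yl]ethyl}-3,3-dimethylcyclohexan-1-one | C=C[C@]1(C)CC[C@@H](Br)[C@](C)(CC[C@@H]2C(C)(C)[C@H](Br)CCC2=O)O1 | intermediate
21 | (1S,2R,4R)-4-bromo-2-{2-[(2S,3R,6S)-3-bromo-6-ethenyl-2,6-dimethyloxan-2-yl]ethyl}-1,3,3-trimethylcyclohexan-1-ol | C=C[C@]1(C)CC[C@@H](Br)[C@](C)(CC[C@@H]2C(C)(C)[C@H](Br)CC[C@]2(C)O)O1 | target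

**Count and risks**
Total: 12 steps. Longest linear sequence: 8 steps (8 → 21, steps 5–12); the oxane branch (steps 1–4) joins at step 10.

Step 11 is the most likely to fail. The oxyphosphonium at the carbinol carbon next to the quaternary centre may ionise instead of being displaced, so that E2 loss to the olefin or 1,2‑methyl migration outruns substitution. The fallback sets out from 19 and returns at 20: chloromethanesulfonyl chloride/pyridine converts the axial alcohol into the discrete, less ionising sulfonate (1S,3R)-3-{2-[(2S,3R,6S)-3-bromo-6-ethenyl-2,6-dimethyloxan-2-yl]ethyl}-2,2-dimethyl-4-oxocyclohexyl chloromethanesulfonate F1, which is then displaced by LiBr in DMF with inversion to give 20.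

Step 10 is next. Slow SN2 at the hindered enolate carbon may let E2 of the primary iodide and proton transfer compete, with loss of the regio‑ and stereochemical information of the enolate. The fallback reverses polarity, sets out from 16 and 7 and returns at 18. NBS converts 16 into (4S)-2-bromo-3,3-dimethyl-4-[(trimethylsilyl)oxy]cyclohexan-1-one F2 (C2 epimers), and Zn/LiCl converts 7 into {2-[(2S,3R,6S)-3-bromo-6-ethenyl-2,6-dimethyloxan-2-yl]ethyl}(iodo)zinc F3. The two are joined by a nickel‑catalysed Negishi‑type sp3–sp3 coupling of the α‑bromo ketone (NiCl2·glyme, pybox‑type ligand, DMA/THF, 0 °C). This needs no basic enolate, both C2 epimers of F2 converge through the planar α‑keto radical, and bond formation is again expected on the face away from the C4 silyloxy group. The product 18 is methanolysed to 19 as in the route.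

Step 1 is third. Capture of the bromonium ion in the 5‑exo mode and at the distal trisubstituted olefin, together with the absent facial bias from the carbinol centre, may leave only a small share of 2. The fallback sets out from 1 and returns at 2: reversible oxymercuration with Hg(OCOCF3)2 in MeNO2 (thermodynamic 6‑endo Markovnikov closure) and NaBr work‑up give bromo[(2S,3R,6S)-6-ethenyl-2,6-dimethyl-2-(4-methylpent-3-en-1-yl)oxan-3-yl]mercury F4, separated from its diastereomer, and brominolysis with Br2/LiBr in pyridine with retention then gives 2.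

Further compounds
F1 | step 11 | (1S,3R)-3-{2-[(2S,3R,6S)-3-bromo-6-ethenyl-2,6-dimethyloxan-2-yl]ethyl}-2,2-dimethyl-4-oxocyclohexyl chloromethanesulfonate | C=C[C@]1(C)CC[C@@H](Br)[C@](C)(CC[C@@H]2C(C)(C)[C@@H](OS(=O)(=O)CCl)CCC2=O)O1
F2 | step 10 | (4S)-2-bromo-3,3-dimethyl-4-[(trimethylsilyl)oxy]cyclohexan-1-one (C2 epimers) | O=C1CC[C@H](O[Si](C)(C)C)C(C)(C)C1Br
F3 | step 10 | {2-[(2S,3R,6S)-3-bromo-6-ethenyl-2,6-dimethyloxan-2-yl]ethyl}(iodo)zinc | C=C[C@]1(C)CC[C@@H](Br)[C@](C)(CC[Zn]I)O1
F4 | step 1 | bromo[(2S,3R,6S)-6-ethenyl-2,6-dimethyl-2-(4-methylpent-3-en-1-yl)oxan-3-yl]mercury | C=C[C@]1(C)CC[C@@H]([Hg]Br)[C@](C)(CCC=C(C)C)O1
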